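**Retrosynthetic overview**
1. GA36 ⇐ double desilylation ⇐ periodate scission of the C-19–C-20 bond of an α-ketol, which releases the C-19 acid and the C-20 aldehyde together.
2. α-Ketol ⇐ bridged cyclopentanone (C-4–C-19(=O)–C-20H2–C-10, α face) ⇐ dissolving-metal opening of the C-20–C-1 bond of a cyclopropyl ketone.
3. Key C–C bond (C-10–C-20, quaternary C-10): intramolecular cyclopropanation of a 1(10)-alkene by the carbenoid of a C-19 diazomethyl ketone. A natively nucleophilic enolate carbon acts as an electrophile (enolonium-type) toward a nucleophilic alkene, and the α-oriented C-19 tether forces C-20 onto the α face.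
4. 1(10)-Ene 19-acid ⇐ palladium/hydride opening of the allylic 19,10-lactone of GA7.
5. Ring order: rings A, B, C and D come intact from GA7. The only rings built are transient: the cyclopropane and the C-4/C-10-bridging cyclopentanone (both in step 5), opened again in steps 6 and 8.

Assumption: GA7 (the 3β-hydroxy-1,16-diene 19,10-lactone gibberellin, a fermentation product sold in bulk as the GA4/GA7 plant-growth-regulator mixture) counts as a commercial starting material. This is therefore a relay synthesis in which C-20 is the only carbon to add. GA36 denotes the target.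

Atom numbering follows the gibberellane skeleton. Centres not named in a description are as in GA7 (5β-H, 6β-carboxyl, 9β-H, C-8 and C-13 unchanged).

**Step 1**
Reactants: 1 GA7; 2 2-(trimethylsilyl)ethanol
Product: 3 GA7 2-(trimethylsilyl)ethyl ester
Conditions: DCC, DMAP (cat), 2 (3 equiv), CH2Cl2, 0 °C to rt
Reagents that add atoms: 2-(trimethylsilyl)ethanol (2), C[Si](C)(C)CCO
Why: Steglich esterification, in which the C-7 carboxyl is the only free acid (C-19 is locked in the lactone) and the primary alcohol 2 in excess outcompetes the hindered axial 3β-OH, so no stereocentre is touched.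

**Step 2**
Reactants: 3 GA7 2-(trimethylsilyl)ethyl ester
Product: 4 3β-hydroxy-1(10)-ene 19-acid 7-[2-(trimethylsilyl)ethyl] ester
Conditions: Pd(PPh3)4 (5 mol %), NaBH4 (2 equiv), THF, 0 °C to rt; pH 4 NaH2PO4 work-up
Reagents that add atoms: none
Why: Tsuji–Trost-type hydrogenolysis of an allylic carboxylate, in which zerovalent palladium ionises the strained tertiary allylic C-10–O bond and hydride from borohydride goes to the less hindered secondary terminus C-2, leaving the more substituted 1(10)-alkene and freeing the C-19 carboxylate; C-2 becomes CH2, so no stereocentre is made, and the saturated ester and the 16-ene are inert.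

**Step 3**
Reactants: 4 3β-hydroxy-1(10)-ene 19-acid 7-[2-(trimethylsilyl)ethyl] ester; 5 tert-butyldimethylsilyl trifluoromethanesulfonate
Product: 6 3-O-TBS ether 19-TBS ester of 4
Conditions: TBSOTf (2.5 equiv), 2,6-lutidine, CH2Cl2, −20 to 0 °C; NaHCO3 wash, Et3N-deactivated silica
Reagents that add atoms: tert-butyldimethylsilyl trifluoromethanesulfonate (5), CC(C)(C)[Si](C)(C)OS(=O)(=O)C(F)(F)F
Why: Lutidine-buffered silylation by a silyl triflate protects the hindered 3β-OH as its ether and turns the C-19 acid into a silyl ester that is a neutral precursor of the acid chloride, so no free acid can relactonise onto the 1(10)-alkene.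

**Step 4**
Reactants: 6 3-O-TBS ether 19-TBS ester of 4; 7 oxalyl chloride; 8 diazomethane
Product: 10 19-diazomethyl ketone (C-19 carbonyl bearing CHN2), via acid chloride 9 (not isolated)
Conditions: (COCl)2 (1.3 equiv), DMF (cat), CH2Cl2, 0 °C to rt; evaporate; CH2N2 (6 equiv), Et2O, 0 °C to rt
Reagents that add atoms: diazomethane (8), C=[N+]=[N-]; oxalyl chloride (7), ClC(=O)C(Cl)=O, supplies only the chlorine of intermediate 9
Why: Conversion of a tert-butyldimethylsilyl ester into the acid chloride by the Vilsmeier reagent generates no HCl (silyl ether, ester and the ene-acid motif survive), and Arndt–Eistert-type acylation of diazomethane then gives the diazoketone, the second equivalent taking up HCl as chloromethane.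

**Step 5**
Reactants: 10 19-diazomethyl ketone
Product: 11 cyclopropyl ketone (C-20 bonded to C-19 C-10 and C-1 on the α face; 1β-H)
Conditions: Cu(acac)2 [copper bis(acetylacetonate)] (5 mol %), toluene, 80 °C, slow addition, 0.005 M
Reagents that add atoms: none
Why: Intramolecular cyclopropanation by a copper carbenoid, in which C-20 (the α-carbon of the C-19 ketone, natively a nucleophilic enolate position) acts as an electrophilic α-keto carbenoid toward the nucleophilic 1(10)-alkene; because the diazoketone hangs from the α-oriented C-19 it can only add on the α face (bicyclo[3.1.0]hexanone mode), which forms the C-10–C-20 bond and sets quaternary C-10 with C-20 α, and copper is chosen over rhodium to suppress insertion into the C-2–H and the ester-deactivated C-6–H bonds.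

**Step 6**
Reactants: 11 cyclopropyl ketone
Product: 13 bridged ketone (C-4–C-19(=O)–C-20H2–C-10 on the α face; C-1 now CH2), via lithium enolate 12 (not isolated)
Conditions: Li (2.2 equiv), liq. NH3/THF, t-BuOH (1 equiv), −78 °C, 10 min; solid NH4Cl, then warm
Reagents that add atoms: none
Why: Dissolving-metal reductive cleavage of a cyclopropyl ketone, in which both ring bonds at C-20 stand about 30° out of the carbonyl plane so that overlap alone does not decide, and the radical anion opens C-20–C-1 because that gives the less substituted carbanion (secondary C-1 rather than tertiary C-10) and lets ring A relax to a chair carrying a two-atom 4,10-bridge shaped like the γ-lactone of 1; t-BuOH protonates C-1, the quench protonates the enolate, and the C-10 centre, the 16-ene and the ester (ketyl formation is far faster at −78 °C without excess lithium) are kept.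

**Step 7**
Reactants: 13 bridged ketone; 14 2-(phenylsulfonyl)-3-phenyloxaziridine
Product: 16 20-hydroxy ketone (C-20 epimers), via potassium enolate 15 (not isolated)
Conditions: KN(SiMe3)2 (1.15 equiv), THF, −78 °C; then 14 (1.5 equiv), −78 °C; NH4Cl quench at −78 °C
Reagents that add atoms: 2-(phenylsulfonyl)-3-phenyloxaziridine (14), O=S(=O)(N1OC1c1ccccc1)c1ccccc1
Why: Davis oxaziridine oxidation of a ketone enolate, in which C-20 is the only enolisable position of the ketone (C-4 is quaternary and the enolate double bond is not at a bridgehead) and is far more acidic than the hindered C-6–H of the ester; the cold quench prevents transposition of the ketol, and the new carbinol centre is destroyed in step 8, so its configuration does not matter.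

**Step 8**
Reactants: 16 20-hydroxy ketone
Product: 17 GA36 3-O-TBS ether 7-[2-(trimethylsilyl)ethyl] ester
Conditions: NaIO4 (3 equiv), THF/H2O 2:1, rt to 40 °C
Reagents that add atoms: water, O (second oxygen of the C-19 carboxyl, through the ketone hydrate; NaIO4 is only the oxidant)
Why: Malaprade-type periodate cleavage of an α-ketol through the hydrate of the strained ketone breaks the C-19–C-20 bond to give the C-19 acid and the C-20 aldehyde at the oxidation levels of the target, at near-neutral pH that leaves the silyl groups, the 16-ene and all stereocentres alone.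

**Step 9**
Reactants: 17 GA36 3-O-TBS ether 7-[2-(trimethylsilyl)ethyl] ester
Product: 18 GA36
Conditions: Bu4NF (6 equiv), THF, 0 to 40 °C; then 1 M HCl to pH 3 at 0 °C
Reagents that add atoms: none
Why: Fluoride-induced desilylation, by β-elimination of the 2-(trimethylsilyl)ethyl ester and Si–O cleavage of the silyl ether, to which the non-enolisable aldehyde, the carboxylates and the 16-ene are inert, so no stereocentre is affected.

**Compound list**
1 | GA7 (3β-hydroxy-1,16-diene, 19,10α-lactone, 7-acid) | C=C1C[C@]23C[C@H]1CC[C@H]2[C@]1(O4)C=C[C@H](O)[C@@](C)(C4=O)[C@H]1[C@@H]3C(=O)O | starting material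
2 | 2-(trimethylsilyl)ethanol | C[Si](C)(C)CCO | starting material
3 | GA7 2-(trimethylsilyl)ethyl ester | C=C1C[C@]23C[C@H]1CC[C@H]2[C@]1(O4)C=C[C@H](O)[C@@](C)(C4=O)[C@H]1[C@@H]3C(=O)OCC[Si](C)(C)C | intermediate
4 | 3β-hydroxy-20-norgibberella-1(10),16-dien-19-oic acid 7-[2-(trimethylsilyl)ethyl] ester | C=C1C[C@]23C[C@H]1CC[C@H]2C1=CC[C@H](O)[C@@](C)(C(=O)O)[C@H]1[C@@H]3C(=O)OCC[Si](C)(C)C | intermediate
5 | tert-butyldimethylsilyl trifluoromethanesulfonate | CC(C)(C)[Si](C)(C)OS(=O)(=O)C(F)(F)F | starting material
6 | 3β-O-TBS ether, 19-TBS ester of 4 | C=C1C[C@]23C[C@H]1CC[C@H]2C1=CC[C@H](O[Si](C)(C)C(C)(C)C)[C@@](C)(C(=O)O[Si](C)(C)C(C)(C)C)[C@H]1[C@@H]3C(=O)OCC[Si](C)(C)C | intermediate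
7 | oxalyl chloride | ClC(=O)C(Cl)=O | starting material
8 | diazomethane (ethereal solution, freshly made from commercial N-methyl-N-nitroso-p-toluenesulfonamide) | C=[N+]=[N-] | starting material
9 | 19-oyl chloride (3β-OTBS, 1(10)-ene, 7-ester) | C=C1C[C@]23C[C@H]1CC[C@H]2C1=CC[C@H](O[Si](C)(C)C(C)(C)C)[C@@](C)(C(Cl)=O)[C@H]1[C@@H]3C(=O)OCC[Si](C)(C)C | intermediate (not isolated)
10 | 19-diazomethyl ketone (4α-diazoacetyl; 3β-OTBS, 1(10)-ene, 7-ester) | C=C1C[C@]23C[C@H]1CC[C@H]2C1=CC[C@H](O[Si](C)(C)C(C)(C)C)[C@@](C)(C(=O)C=[N+]=[N-])[C@H]1[C@@H]3C(=O)OCC[Si](C)(C)C | intermediate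
11 | cyclopropyl ketone: C-20 (CH) bonded to C-19 (C=O), C-10 and C-1, all on the α face; 1β-H; 3β-OTBS, 7-ester | C=C1C[C@]23C[C@H]1CC[C@H]2[C@]14[C@@H]5C[C@H](O[Si](C)(C)C(C)(C)C)[C@@](C)(C(=O)[C@H]45)[C@H]1[C@@H]3C(=O)OCC[Si](C)(C)C | intermediate
12 | lithium enolate of 13 (C-19(OLi)=C-20) | C=C1C[C@]23C[C@H]1CC[C@H]2[C@]14CC[C@H](O[Si](C)(C)C(C)(C)C)[C@@](C)(C([O-])=C4)[C@H]1[C@@H]3C(=O)OCC[Si](C)(C)C.[Li+] | intermediate (not isolated)
13 | bridged ketone: C-19(=O)–C-20H2 bridge from C-4 to C-10 on the α face; 3β-OTBS, 7-ester | C=C1C[C@]23C[C@H]1CC[C@H]2[C@]14CC[C@H](O[Si](C)(C)C(C)(C)C)[C@@](C)(C(=O)C4)[C@H]1[C@@H]3C(=O)OCC[Si](C)(C)C | intermediate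
14 | 2-(phenylsulfonyl)-3-phenyloxaziridine (racemic Davis reagent) | O=S(=O)(N1OC1c1ccccc1)c1ccccc1 | starting material
15 | potassium enolate of 13 (C-19(OK)=C-20) | C=C1C[C@]23C[C@H]1CC[C@H]2[C@]14CC[C@H](O[Si](C)(C)C(C)(C)C)[C@@](C)(C([O-])=C4)[C@H]1[C@@H]3C(=O)OCC[Si](C)(C)C.[K+] | intermediate (not isolated)
16 | 20-hydroxy derivative of 13 (α-ketol; C-20 epimers, configuration not defined because it is destroyed in step 8) | C=C1C[C@]23C[C@H]1CC[C@H]2[C@]14CC[C@H](O[Si](C)(C)C(C)(C)C)[C@@](C)(C(=O)C4O)[C@H]1[C@@H]3C(=O)OCC[Si](C)(C)C | intermediate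
17 | GA36 3-O-TBS ether 7-[2-(trimethylsilyl)ethyl] ester (19-acid, 20-aldehyde, drawn open; in equilibrium with the 19,20-lactol) | C=C1C[C@]23C[C@H]1CC[C@H]2[C@]1(C=O)CC[C@H](O[Si](C)(C)C(C)(C)C)[C@@](C)(C(=O)O)[C@H]1[C@@H]3C(=O)OCC[Si](C)(C)C | intermediate
18 | GA36 (3β-hydroxy, 16-ene, 7- and 19-carboxylic acids, 20-aldehyde on C-10α) | C=C1C[C@]23C[C@H]1CC[C@H]2[C@]1(C=O)CC[C@H](O)[C@@](C)(C(=O)O)[C@H]1[C@@H]3C(=O)O | target

**Totals**
Total step count: 9. Longest linear sequence: 9 steps (1 to 18).

**Three steps most likely to fail**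

Step 2 (palladium/hydride lactone opening). The hydride may go to C-10, or the hindered lactone may ionise poorly. The fallback sets out from 1 and comes back at 4. Lithium in liquid NH3/THF at −78 °C (then NH4Cl) cleaves the allylic lactone of unprotected 1, whose carboxylate and alkoxide protect themselves, to the ene diacid F1. Iodolactonisation (I2 1.0 equiv, NaHCO3, aqueous THF, 0 °C) re-closes the 19,10-lactone and gives the 1β-iodo lactone acid F2, in which only the C-7 acid is free. DCC/DMAP with 2 then gives the iodolactone ester F3. Zinc dust with NH4Cl in ethanol reductively eliminates the anti-periplanar 1β-iodide and 10α-carboxylate to return 4.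

Step 5 (key cyclopropanation). The carbenoid may be diverted into C–H insertion at C-2, Wolff rearrangement or dimer. The fallback sets out from 10 and comes back at 11, and uses no metal carbenoid. Warming 10 in toluene (80 °C, dark, neutral glassware to avoid tautomerisation) lets the diazoketone add as a 1,3-dipole across the 1(10)-alkene, under the same α-face tether control, to give the 1-pyrazoline F4. Irradiation at 350 nm in benzene extrudes N2 and closes the cyclopropane of 11.

Step 6 (reductive scission of the cyclopropane). The other ring bond, C-20–C-10, overlaps nearly as well; its cleavage would move C-20 to C-1 and destroy the key bond, and excess lithium may attack the ester. The fallback sets out from 11 and comes back at 13. It replaces electron transfer by a two-electron nucleophilic opening, in which only the secondary C-1 can be attacked because the other terminus, C-10, is quaternary. Sodium benzeneselenolate (PhSeH, NaH, 18-crown-6, THF, 60 °C; NH4Cl) adds in homoconjugate fashion at C-1 by backside displacement of C-20 and gives the 1β-phenylselanyl bridged ketone F5. Bu3SnH and AIBN (cat) in toluene at 90 °C then replace selenium by hydrogen to give 13.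

**Further compounds**
F1 | step 2 | 3β-hydroxy-20-norgibberella-1(10),16-diene-7,19-dioic acid | C=C1C[C@]23C[C@H]1CC[C@H]2C1=CC[C@H](O)[C@@](C)(C(=O)O)[C@H]1[C@@H]3C(=O)O
F2 | step 2 | 1β-iodo-3β-hydroxy-16-ene 19,10α-lactone 7-acid | C=C1C[C@]23C[C@H]1CC[C@H]2[C@]1(O4)[C@H](I)C[C@H](O)[C@@](C)(C4=O)[C@H]1[C@@H]3C(=O)O
F3 | step 2 | 2-(trimethylsilyl)ethyl ester of F2 | C=C1C[C@]23C[C@H]1CC[C@H]2[C@]1(O4)[C@H](I)C[C@H](O)[C@@](C)(C4=O)[C@H]1[C@@H]3C(=O)OCC[Si](C)(C)C
F4 | step 5 | 1-pyrazoline (C-20–N=N–C-1 bridge on the α face, C-20 also bonded to C-19 and C-10; 3β-OTBS, 7-ester) | C=C1C[C@]23C[C@H]1CC[C@H]2[C@]14[C@@H]5C[C@H](O[Si](C)(C)C(C)(C)C)[C@@](C)(C(=O)[C@H]4N=N5)[C@H]1[C@@H]3C(=O)OCC[Si](C)(C)C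
F5 | step 6 | 1β-phenylselanyl derivative of 13 (3β-OTBS, 7-ester) | C=C1C[C@]23C[C@H]1CC[C@H]2[C@]14[C@H]([Se]c5ccccc5)C[C@H](O[Si](C)(C)C(C)(C)C)[C@@](C)(C(=O)C4)[C@H]1[C@@H]3C(=O)OCC[Si](C)(C)C
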